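**Plan**

- Feature used: in ring C (the pyran ring) of this flavan, C2 carries O1 and the ring B aryl group and is joined to C4 only through the unsubstituted methylene C3. A formyl group lent to C3 makes O1–C2 an oxa-Michael bond and C3–C4 an aldol bond, and can be taken off afterwards.
- Retrosynthesis: remove the three MOM ethers, put CHO back on C3 and the C3=C4 double bond back in, then cut O1–C2 and C3–C4. This gives a prenylated salicylaldehyde (ring A) and a cinnamaldehyde (ring B). The prenyl C–C bond goes back to an aryl ether (Claisen), the enal C=C to a Wittig reaction.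
- Forward: ring A aldehyde 7 (steps 1–4) and ring B enal 11 (steps 5–6) are made separately and joined in step 7, which closes ring C. The enal is then saturated (step 8), the formyl group removed (step 9) and the phenols set free (step 10).
- Stereochemistry: C2 is the only stereocentre. It is set in step 7 by the chiral amine catalyst and is protected afterwards by keeping the β-aryloxy aldehyde away from base.

Key step: step 7

Assumption: the (S)-configured diphenylprolinol trimethylsilyl ether is taken to send the phenol to the Si face of the β-carbon of the E-iminium ion (usual shielding model), which corresponds to (2R)-15 and, after loss of the formyl group, to the (2S)-target; if the sense proved opposite, the (R)-catalyst would be used with nothing else changed.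

Remark: C3 of 17 is expected as a mixture of epimers; this is of no consequence because C3 becomes CH2 in step 9.

**Route**

Step 1
Reactants: 1 2,4,6-trihydroxybenzaldehyde
Product: 2 2-hydroxy-4,6-bis(methoxymethoxy)benzaldehyde
Conditions: MOMCl (2.2 equiv), i-Pr2NEt, CH2Cl2, 0 °C to rt
Reagents that add atoms: chloromethyl methyl ether, COCCl
Why: Williamson-type O-alkylation (MOM protection) should take the para hydroxyl and one ortho hydroxyl, while the second ortho hydroxyl stays free because its hydrogen bond to the formyl oxygen lowers its nucleophilicity.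

Step 2
Reactants: 2 2-hydroxy-4,6-bis(methoxymethoxy)benzaldehyde; 3 3-chloro-3-methylbut-1-yne
Product: 4 4,6-bis(methoxymethoxy)-2-(2-methylbut-3-yn-2-yloxy)benzaldehyde
Conditions: 3 (1.5 equiv), CuCl2·2H2O (1 mol %), DBU, MeCN, 0 °C to rt
Reagents that add atoms: none
Why: Copper-catalysed O-propargylation of a phenol by a tertiary propargylic chloride, in which DBU frees the chelated phenoxide and the copper-stabilised propargylic cation should be captured at its tertiary carbon, fixing the reverse-prenyl connectivity needed for step 4.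

Step 3
Reactants: 4 4,6-bis(methoxymethoxy)-2-(2-methylbut-3-yn-2-yloxy)benzaldehyde
Product: 5 4,6-bis(methoxymethoxy)-2-(2-methylbut-3-en-2-yloxy)benzaldehyde
Conditions: H2 (1 atm), Pd/CaCO3 poisoned with Pb(OAc)2, quinoline, EtOAc, rt
Reagents that add atoms: none
Why: Semihydrogenation of the terminal alkyne over lead-poisoned palladium should stop at the alkene and leave the aryl aldehyde and the MOM acetals unchanged.

Step 4
Reactants: 5 4,6-bis(methoxymethoxy)-2-(2-methylbut-3-en-2-yloxy)benzaldehyde
Product: 7 2-hydroxy-4,6-bis(methoxymethoxy)-3-(3-methylbut-2-enyl)benzaldehyde, via Claisen dienone 6 (not isolated)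
Conditions: PhMe, 110 °C
Reagents that add atoms: none
Why: Aromatic Claisen rearrangement, a [3,3]-sigmatropic shift of the 1,1-dimethylallyl ether to the only unsubstituted ortho carbon, should give dienone 6, whose tautomerisation restores the chelated phenol and leaves a linear prenyl group between that hydroxyl and the neighbouring MOM ether.

Step 5
Reactants: 8 3-hydroxy-5-methoxybenzaldehyde
Product: 9 3-methoxy-5-(methoxymethoxy)benzaldehyde
Conditions: MOMCl (1.2 equiv), i-Pr2NEt, CH2Cl2, 0 °C to rt
Reagents that add atoms: chloromethyl methyl ether, COCCl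
Why: Williamson-type MOM protection of the single phenol keeps it from acting as a competing oxa-Michael donor in step 7 and lets it be freed together with the ring A phenols at the end.

Step 6
Reactants: 9 3-methoxy-5-(methoxymethoxy)benzaldehyde; 10 (triphenylphosphoranylidene)acetaldehyde
Product: 11 (E)-3-[3-methoxy-5-(methoxymethoxy)phenyl]prop-2-enal
Conditions: 10 (1.1 equiv), PhMe, 80 °C
Reagents that add atoms: none
Why: Wittig olefination with the stabilised formyl ylide should give the E-enal in one operation, the ylide being kept near one equivalent to limit a second homologation.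

Step 7
Reactants: 7 2-hydroxy-4,6-bis(methoxymethoxy)-3-(3-methylbut-2-enyl)benzaldehyde; 11 (E)-3-[3-methoxy-5-(methoxymethoxy)phenyl]prop-2-enal
Product: 15 (2R)-5,7-bis(methoxymethoxy)-2-[3-methoxy-5-(methoxymethoxy)phenyl]-8-(3-methylbut-2-enyl)-2H-chromene-3-carbaldehyde, via iminium ion 12 (not isolated), via oxa-Michael enamine 13 (not isolated), via aldol iminium ion 14 (not isolated)
Conditions: 11 (1.3 equiv), (S)-2-[diphenyl(trimethylsilyloxy)methyl]pyrrolidine (20 mol %), 2-nitrobenzoic acid (20 mol %), 4 Å molecular sieves, PhMe, rt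
Reagents that add atoms: none
Why: The secondary amine condenses with enal 11 to the E-iminium ion 12, the phenol of 7 adds to its β-carbon (O1–C2) to give enamine 13, and the enamine carbon then attacks the neighbouring aryl aldehyde (C3–C4) to give 14, from which water is lost and the amine is released by hydrolysis. The closest known reaction type is the diarylprolinol silyl ether-catalysed oxa-Michael/aldol condensation of salicylaldehydes with cinnamaldehydes to 2-aryl-2H-chromene-3-carbaldehydes. Ring C closes in the aldol event as a 6-(enolexo)-exo-trig cyclisation, made irreversible by the dehydration that follows. The C2 stereocentre is controlled by the catalyst: its diphenyl(trimethylsilyloxy)methyl group blocks one face of 12, so the phenol should approach the Si face of the β-carbon and give the (2R) descriptor of 15, which is the spatial arrangement of the (2S)-target once the formyl group has gone. The step needs regio- and chemoselectivity, secured because 7 has a single free hydroxyl, placed between the formyl-bearing and prenyl-bearing carbons, because the ring B phenol of 11 is masked, and because the hindered, chelated aryl aldehyde of 7 does not compete with 11 for iminium formation. The low electrophilicity of that aldehyde should slow but not stop the intramolecular aldol step, hence the acid co-catalyst, the sieves and the generous catalyst loading.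

Step 8
Reactants: 15 (2R)-5,7-bis(methoxymethoxy)-2-[3-methoxy-5-(methoxymethoxy)phenyl]-8-(3-methylbut-2-enyl)-2H-chromene-3-carbaldehyde
Product: 17 (2S)-5,7-bis(methoxymethoxy)-2-[3-methoxy-5-(methoxymethoxy)phenyl]-8-(3-methylbut-2-enyl)-3,4-dihydro-2H-chromene-3-carbaldehyde, via silyl enol ether 16 (not isolated)
Conditions: [(Ph3P)CuH]6 (0.4 equiv), TBSCl (1.5 equiv), PhMe, rt; then TBAF, AcOH, THF, 0 °C
Reagents that add atoms: none
Why: Conjugate reduction of the enal by the copper hydride cluster should deliver hydride to C4, the copper enolate being trapped at once as silyl enol ether 16 so that aryloxide expulsion from C3 is given no time, and buffered fluoride then protonates C3, while the isolated prenyl alkene, the MOM ethers and C2 remain untouched.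

Step 9
Reactants: 17 (2S)-5,7-bis(methoxymethoxy)-2-[3-methoxy-5-(methoxymethoxy)phenyl]-8-(3-methylbut-2-enyl)-3,4-dihydro-2H-chromene-3-carbaldehyde
Product: 18 (2S)-5,7-bis(methoxymethoxy)-2-[3-methoxy-5-(methoxymethoxy)phenyl]-8-(3-methylbut-2-enyl)-3,4-dihydro-2H-chromene
Conditions: RhCl(PPh3)3 (1.1 equiv), degassed PhMe, 110 °C
Reagents that add atoms: none
Why: Tsuji–Wilkinson decarbonylation, in which oxidative addition of the formyl C–H bond to rhodium, CO migration to the metal and C–H reductive elimination should replace CHO by H under neutral aprotic conditions, so that no C3 enolate arises, C2 is untouched and both C3 epimers converge on one CH2 compound.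

Step 10
Reactants: 18 (2S)-5,7-bis(methoxymethoxy)-2-[3-methoxy-5-(methoxymethoxy)phenyl]-8-(3-methylbut-2-enyl)-3,4-dihydro-2H-chromene
Product: 19 (2S)-2-(3-hydroxy-5-methoxyphenyl)-8-(3-methylbut-2-enyl)-3,4-dihydro-2H-chromene-5,7-diol
Conditions: 3 M aq HCl, MeOH, 40 °C
Reagents that add atoms: none
Why: Acid-catalysed acetal exchange with methanol (MOM cleavage) should release all three phenols, the benzylic C2–O1 bond being slow to ionise because ring B carries its oxygens meta to C2, and the mild temperature being chosen to spare the prenyl group from cyclisation onto the 7-hydroxyl.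

**Compound list**

1 | 2,4,6-trihydroxybenzaldehyde | O=Cc1c(O)cc(O)cc1O | starting material
2 | 2-hydroxy-4,6-bis(methoxymethoxy)benzaldehyde | O=Cc1c(O)cc(OCOC)cc1OCOC | intermediate
3 | 3-chloro-3-methylbut-1-yne | CC(C)(Cl)C#C | starting material
4 | 4,6-bis(methoxymethoxy)-2-(2-methylbut-3-yn-2-yloxy)benzaldehyde | O=Cc1c(OC(C)(C)C#C)cc(OCOC)cc1OCOC | intermediate
5 | 4,6-bis(methoxymethoxy)-2-(2-methylbut-3-en-2-yloxy)benzaldehyde | O=Cc1c(OC(C)(C)C=C)cc(OCOC)cc1OCOC | intermediate
6 | 2,4-bis(methoxymethoxy)-5-(3-methylbut-2-enyl)-6-oxocyclohexa-1,3-diene-1-carbaldehyde (Claisen dienone, racemic at the sp3 ring carbon, not isolated) | O=CC1=C(OCOC)C=C(OCOC)C(CC=C(C)C)C1=O | intermediate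
7 | 2-hydroxy-4,6-bis(methoxymethoxy)-3-(3-methylbut-2-enyl)benzaldehyde | O=Cc1c(O)c(CC=C(C)C)c(OCOC)cc1OCOC | intermediate
8 | 3-hydroxy-5-methoxybenzaldehyde | COc1cc(O)cc(C=O)c1 | starting material
9 | 3-methoxy-5-(methoxymethoxy)benzaldehyde | COCOc1cc(OC)cc(C=O)c1 | intermediate
10 | (triphenylphosphoranylidene)acetaldehyde | O=CC=P(c1ccccc1)(c1ccccc1)c1ccccc1 | starting material
11 | (E)-3-[3-methoxy-5-(methoxymethoxy)phenyl]prop-2-enal | COCOc1cc(OC)cc(/C=C/C=O)c1 | intermediate
12 | iminium ion of 11 with the (S)-catalyst, 2-nitrobenzoate salt: (2S)-2-[diphenyl(trimethylsilyloxy)methyl]-1-[(E)-3-[3-methoxy-5-(methoxymethoxy)phenyl]prop-2-enylidene]pyrrolidinium (not isolated) | COCOc1cc(OC)cc(/C=C/C=[N+]2CCC[C@H]2C(O[Si](C)(C)C)(c2ccccc2)c2ccccc2)c1.[O-]C(=O)c1ccccc1[N+](=O)[O-] | intermediate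
13 | oxa-Michael enamine: (E)-enamine of the (S)-catalyst in which the former β-carbon, (S)-configured, bears the ring B aryl group and the aryloxy group of 7 with its formyl group still free (not isolated) | COc1cc(OCOC)cc([C@H](/C=C/N2CCC[C@H]2C(O[Si](C)(C)C)(c2ccccc2)c2ccccc2)Oc2c(C=O)c(OCOC)cc(OCOC)c2CC=C(C)C)c1 | intermediate
14 | aldol iminium ion, 2-nitrobenzoate salt: (2S)-4-hydroxychroman closed at C3–C4, C3 bearing the CH=N+ link to the (S)-catalyst, C3 and C4 undefined (not isolated) | COc1cc(OCOC)cc([C@@H]2C(C=[N+]3CCC[C@H]3C(O[Si](C)(C)C)(c3ccccc3)c3ccccc3)C(O)c3c(OCOC)cc(OCOC)c(CC=C(C)C)c3O2)c1.[O-]C(=O)c1ccccc1[N+](=O)[O-] | intermediate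
15 | (2R)-5,7-bis(methoxymethoxy)-2-[3-methoxy-5-(methoxymethoxy)phenyl]-8-(3-methylbut-2-enyl)-2H-chromene-3-carbaldehyde | COc1cc(OCOC)cc([C@@H]2C(C=O)=Cc3c(OCOC)cc(OCOC)c(CC=C(C)C)c3O2)c1 | intermediate
16 | (2R)-3-[(tert-butyldimethylsilyloxy)methylidene]-5,7-bis(methoxymethoxy)-2-[3-methoxy-5-(methoxymethoxy)phenyl]-8-(3-methylbut-2-enyl)-3,4-dihydro-2H-chromene, enol ether geometry undefined (not isolated) | COc1cc(OCOC)cc([C@@H]2C(=CO[Si](C)(C)C(C)(C)C)Cc3c(OCOC)cc(OCOC)c(CC=C(C)C)c3O2)c1 | intermediate
17 | (2S)-5,7-bis(methoxymethoxy)-2-[3-methoxy-5-(methoxymethoxy)phenyl]-8-(3-methylbut-2-enyl)-3,4-dihydro-2H-chromene-3-carbaldehyde, C3 epimers (C3 undefined) | COc1cc(OCOC)cc([C@@H]2C(C=O)Cc3c(OCOC)cc(OCOC)c(CC=C(C)C)c3O2)c1 | intermediate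
18 | (2S)-5,7-bis(methoxymethoxy)-2-[3-methoxy-5-(methoxymethoxy)phenyl]-8-(3-methylbut-2-enyl)-3,4-dihydro-2H-chromene | COc1cc(OCOC)cc([C@@H]2CCc3c(OCOC)cc(OCOC)c(CC=C(C)C)c3O2)c1 | intermediate
19 | (2S)-2-(3-hydroxy-5-methoxyphenyl)-8-(3-methylbut-2-enyl)-3,4-dihydro-2H-chromene-5,7-diol | COc1cc(O)cc([C@@H]2CCc3c(O)cc(O)c(CC=C(C)C)c3O2)c1 | target

**Step count**

Total: 10 steps. Longest linear sequence: 8 steps (steps 1–4 and 7–10); steps 5–6 form the second branch.

**Steps most likely to fail**

Step 7. The enamine aldol onto the di-ortho-substituted, electron-rich aryl aldehyde may be so slow that the reversible oxa-Michael addition equilibrates, with loss of both conversion and facial selectivity. The fallback sets out from 7 and 9 and comes back at 18. It closes ring C at O1–C2 by an invertive etherification of a carbinol whose configuration comes from a reagent-controlled ketone reduction.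
- MeMgBr (THF, 0 °C) adds to 9 to give 1-[3-methoxy-5-(methoxymethoxy)phenyl]ethanol F1.
- Dess–Martin oxidation gives 1-[3-methoxy-5-(methoxymethoxy)phenyl]ethanone F2.
- Claisen–Schmidt condensation of F2 with 7 (KOH, EtOH, rt) gives (E)-3-[2-hydroxy-4,6-bis(methoxymethoxy)-3-(3-methylbut-2-enyl)phenyl]-1-[3-methoxy-5-(methoxymethoxy)phenyl]prop-2-en-1-one F3.
- Conjugate reduction with [(Ph3P)CuH]6 in wet THF gives 3-[2-hydroxy-4,6-bis(methoxymethoxy)-3-(3-methylbut-2-enyl)phenyl]-1-[3-methoxy-5-(methoxymethoxy)phenyl]propan-1-one F4.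
- Corey–Bakshi–Shibata reduction with (S)-2-methyl-CBS-oxazaborolidine and BH3·SMe2 should give (1R)-3-[2-hydroxy-4,6-bis(methoxymethoxy)-3-(3-methylbut-2-enyl)phenyl]-1-[3-methoxy-5-(methoxymethoxy)phenyl]propan-1-ol F5.
- Intramolecular Mitsunobu etherification (PPh3, DIAD, THF, 0 °C) with inversion at the carbinol carbon should give 18, so that steps 7–9 are bypassed.

Step 8. On hydride delivery the C3 enolate may expel the aryloxide, which opens ring C and puts C2 at risk, or the hydride may add to the carbonyl group instead. The fallback sets out from 15 and comes back at 18. It reverses the order of events so that no enolate is ever formed. RhCl(PPh3)3 (1.1 equiv, PhMe, 90 °C) decarbonylates the enal directly to (2S)-5,7-bis(methoxymethoxy)-2-[3-methoxy-5-(methoxymethoxy)phenyl]-8-(3-methylbut-2-enyl)-2H-chromene F6. Diimide, generated from 2-nitrobenzenesulfonyl hydrazide and Et3N in CH2Cl2 at rt, should then reduce the cis-disubstituted C3=C4 bond in preference to the trisubstituted prenyl alkene and give 18. The chromene F6 is kept cold and in the dark to avoid electrocyclic ring opening.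

Step 9. After CO extrusion the secondary alkylrhodium hydride may undergo β-hydride or β-aryloxy elimination instead of C–H reductive elimination, or the hindered α-branched aldehyde may react only sluggishly. The fallback sets out from 17 and comes back at 18. It changes the oxidation level and removes the carbon by a radical path. Pinnick oxidation (NaClO2, NaH2PO4, excess 2-methylbut-2-ene, t-BuOH/H2O) gives (2S)-5,7-bis(methoxymethoxy)-2-[3-methoxy-5-(methoxymethoxy)phenyl]-8-(3-methylbut-2-enyl)-3,4-dihydro-2H-chromene-3-carboxylic acid F7. Coupling with N-hydroxypyridine-2-thione (DCC, CH2Cl2, dark) gives the thiohydroxamate ester (2-thioxopyridin-1(2H)-yl ester of F7) F8. Visible-light photolysis in the presence of t-BuSH (Barton reductive decarboxylation) should give 18.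

**Further compounds**

F1 | step 7 | 1-[3-methoxy-5-(methoxymethoxy)phenyl]ethanol (racemic) | COCOc1cc(OC)cc(C(C)O)c1
F2 | step 7 | 1-[3-methoxy-5-(methoxymethoxy)phenyl]ethanone | COCOc1cc(OC)cc(C(C)=O)c1
F3 | step 7 | (E)-3-[2-hydroxy-4,6-bis(methoxymethoxy)-3-(3-methylbut-2-enyl)phenyl]-1-[3-methoxy-5-(methoxymethoxy)phenyl]prop-2-en-1-one | COCOc1cc(OC)cc(C(=O)/C=C/c2c(O)c(CC=C(C)C)c(OCOC)cc2OCOC)c1
F4 | step 7 | 3-[2-hydroxy-4,6-bis(methoxymethoxy)-3-(3-methylbut-2-enyl)phenyl]-1-[3-methoxy-5-(methoxymethoxy)phenyl]propan-1-one | COCOc1cc(OC)cc(C(=O)CCc2c(O)c(CC=C(C)C)c(OCOC)cc2OCOC)c1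
F5 | step 7 | (1R)-3-[2-hydroxy-4,6-bis(methoxymethoxy)-3-(3-methylbut-2-enyl)phenyl]-1-[3-methoxy-5-(methoxymethoxy)phenyl]propan-1-ol | COCOc1cc(OC)cc([C@H](O)CCc2c(O)c(CC=C(C)C)c(OCOC)cc2OCOC)c1
F6 | step 8 | (2S)-5,7-bis(methoxymethoxy)-2-[3-methoxy-5-(methoxymethoxy)phenyl]-8-(3-methylbut-2-enyl)-2H-chromene | COc1cc(OCOC)cc([C@@H]2C=Cc3c(OCOC)cc(OCOC)c(CC=C(C)C)c3O2)c1
F7 | step 9 | (2S)-5,7-bis(methoxymethoxy)-2-[3-methoxy-5-(methoxymethoxy)phenyl]-8-(3-methylbut-2-enyl)-3,4-dihydro-2H-chromene-3-carboxylic acid (C3 undefined) | COc1cc(OCOC)cc([C@@H]2C(C(=O)O)Cc3c(OCOC)cc(OCOC)c(CC=C(C)C)c3O2)c1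
F8 | step 9 | 2-thioxopyridin-1(2H)-yl (2S)-5,7-bis(methoxymethoxy)-2-[3-methoxy-5-(methoxymethoxy)phenyl]-8-(3-methylbut-2-enyl)-3,4-dihydro-2H-chromene-3-carboxylate (C3 undefined) | COc1cc(OCOC)cc([C@@H]2C(C(=O)On3ccccc3=S)Cc3c(OCOC)cc(OCOC)c(CC=C(C)C)c3O2)c1
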